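**Retrosynthetic overview** (benzofuranone numbering O1, C2, C3, C3a, C4–C7, C7a)
- The strategy rests on lactone oxygen O1, which sits between carbonyl C2 and C7a in the five-membered lactone ring B fused to carbocycle ring A. Without O1, ring B is a four-membered ketone fused to ring A, i.e. a benzocyclobutenone.
- Endgame disconnections: the 5-O-methyl group (enol etherification), the quinone methide (dehydrogenation of a catechol lactone), the three methyl ethers, and the C3–aryl bond (palladium-catalysed lactone α-arylation). These lead back to 5,6-dimethoxy-4,7-diphenylbenzofuran-2(3H)-one.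
- Key disconnection: removal of O1 from that lactone gives 3,4-dimethoxy-2,5-diphenylbenzocyclobutenone (forward: Baeyer–Villiger oxygen insertion with aryl migration).
- The benzocyclobutenone comes from a ketene acetal [2+2] adduct of a C2-symmetric aryne. The aryne comes from the monobromide of 2,3-dimethoxy-1,4-diphenylbenzene, itself made by twofold Suzuki–Miyaura coupling.
- Ring order: ring A is bought; the four-membered ring is closed on it in step 3 and expanded to lactone ring B in step 5.

Key step: step 5

Remark: the 3-aryl lactone intermediates carry a C3 stereocentre and are taken as racemates; it is erased on oxidation to the quinone methide, and the target has no stereocentre.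

**Step 1**
Reactants: 1 1,4-dibromo-2,3-dimethoxybenzene; 2 phenylboronic acid (2.4 equiv)
Product: 3 2,3-dimethoxy-1,4-diphenylbenzene
Conditions: Pd(PPh3)4 (5 mol %), K2CO3, toluene/EtOH/H2O, 90 °C
Reagents that add atoms: none
Why: Twofold Suzuki–Miyaura coupling at two equivalent C–Br bonds, which tolerates the ortho methoxy groups and raises no regiochemical question.

**Step 2**
Reactants: 3 2,3-dimethoxy-1,4-diphenylbenzene
Product: 4 1-bromo-3,4-dimethoxy-2,5-diphenylbenzene
Conditions: NBS (1.05 equiv), cat. TFA, MeCN, 0 °C to rt, dark
Reagents that add atoms: N-bromosuccinimide, O=C1CCC(=O)N1Br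
Why: Electrophilic aromatic bromination, in which the two free positions of the central ring are equivalent and each lies para to a methoxy group, so this ring should react before the pendant phenyls, and the first bromine slows a second substitution.

**Step 3**
Reactants: 4 1-bromo-3,4-dimethoxy-2,5-diphenylbenzene; 5 1,1-dimethoxyethene (3 equiv)
Product: 7 3,4,7,7-tetramethoxy-2,5-diphenylbicyclo[4.2.0]octa-1,3,5-triene, via 4,5-dimethoxy-3,6-diphenylbenzyne 6 (not isolated)
Conditions: NaNH2 (3 equiv), THF, reflux
Reagents that add atoms: none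
Why: Aryne [2+2] cycloaddition with a ketene acetal: NaNH2 removes the only proton ortho to bromine, bromide leaves, and the electron-rich alkene adds stepwise to the symmetric aryne, whose two reactive carbons are equivalent, so one cyclobutene acetal should form.

**Step 4**
Reactants: 7 3,4,7,7-tetramethoxy-2,5-diphenylbicyclo[4.2.0]octa-1,3,5-triene
Product: 8 3,4-dimethoxy-2,5-diphenylbicyclo[4.2.0]octa-1,3,5-trien-7-one
Conditions: 1 M HCl, THF, rt
Reagents that add atoms: water, O
Why: Acid-catalysed acetal hydrolysis, which is fast for this dimethyl ketal under conditions that leave the aryl methyl ethers untouched.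

**Step 5**
Reactants: 8 3,4-dimethoxy-2,5-diphenylbicyclo[4.2.0]octa-1,3,5-trien-7-one
Product: 10 5,6-dimethoxy-4,7-diphenylbenzofuran-2(3H)-one, via Criegee peroxyhemiketal 9 (not isolated)
Conditions: mCPBA (1.3 equiv), CH2Cl2, 0 °C to rt
Reagents that add atoms: 3-chloroperoxybenzoic acid, OOC(=O)c1cccc(Cl)c1
Why: The peracid adds to the strained four-membered ketone of 8 to give the Criegee peroxyhemiketal 9, and loss of 3-chlorobenzoate is coupled to a 1,2-shift of the aryl carbon (C6 of 8, C7a of 10) from the carbonyl carbon to oxygen, so that O1 is inserted and the O1–C2 and O1–C7a bonds are formed. This is a Baeyer–Villiger oxidation, the known course of peracid oxidation of benzocyclobutenones to benzofuran-2(3H)-ones. Lactone ring B is closed by ring expansion of the four-membered ring through this shift, not by an end-to-end cyclisation, and the strain of the cyclobutenone is released. No stereocentre is formed. The step needs aryl and not methylene migration, because methylene migration would lead to the isomeric isobenzofuranone; the migrating aryl carbon lies para to the methoxy group that ends at C5 and can carry positive charge in the transition state, whereas the competitor is an unactivated primary carbon. The arene has no free position, so ring hydroxylation by the peracid is not expected.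

**Step 6**
Reactants: 10 5,6-dimethoxy-4,7-diphenylbenzofuran-2(3H)-one; 11 4-bromoanisole (1.2 equiv)
Product: 12 5,6-dimethoxy-3-(4-methoxyphenyl)-4,7-diphenylbenzofuran-2(3H)-one (racemic)
Conditions: Pd(OAc)2 (5 mol %), XPhos (10 mol %), K3PO4 (3 equiv), toluene, 90 °C, Ar
Reagents that add atoms: none
Why: Palladium-catalysed α-arylation of a lactone enolate, in which the acidic C3 methylene is deprotonated by K3PO4, the bulky biarylphosphine drives reductive elimination at the hindered carbon, and the flanking C4 phenyl together with the weakly nucleophilic product enolate should stop the reaction at monoarylation, C3 being formed as the racemate.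

**Step 7**
Reactants: 12 5,6-dimethoxy-3-(4-methoxyphenyl)-4,7-diphenylbenzofuran-2(3H)-one
Product: 13 5,6-dihydroxy-3-(4-hydroxyphenyl)-4,7-diphenylbenzofuran-2(3H)-one (racemic)
Conditions: BBr3 (6 equiv), CH2Cl2, −78 °C to rt; degassed aqueous work-up
Reagents that add atoms: none
Why: Lewis acid cleavage of aryl methyl ethers, in which BBr3 binds each methoxy oxygen and bromide removes the methyl group, while the aryl ester lactone is not cleaved at or below rt and any opened material should reclose on acidic work-up.

**Step 8**
Reactants: 13 5,6-dihydroxy-3-(4-hydroxyphenyl)-4,7-diphenylbenzofuran-2(3H)-one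
Product: 14 5-hydroxy-3-(4-hydroxyphenyl)-4,7-diphenyl-1-benzofuran-2,6-dione (xylerythrin)
Conditions: DDQ (1.0 equiv), THF, 0 °C to rt
Reagents that add atoms: none
Why: Quinone dehydrogenation, in which DDQ removes the hydrogens on O6 and C3 and the only closed-shell product is the para-quinone methide with C6=O, C3=C3a and an enolic 5-OH, so that the C3 stereocentre is erased.

**Step 9**
Reactants: 14 5-hydroxy-3-(4-hydroxyphenyl)-4,7-diphenyl-1-benzofuran-2,6-dione
Product: 15 3-(4-hydroxyphenyl)-5-methoxy-4,7-diphenyl-1-benzofuran-2,6-dione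
Conditions: MeOH, TsOH (cat.), 3 Å molecular sieves, 40 °C
Reagents that add atoms: methanol, CO
Why: Acid-catalysed enol etherification of a vinylogous acid (Fischer type), in which the 5-OH is the enol of the C5/C6 dicarbonyl pair and is linked through C4=C3a–C3 to the lactone carbonyl, so that protonation makes C5 electrophilic, methanol adds and water leaves, a path that the 4'-phenol does not have.

**Compound list**
1 | 1,4-dibromo-2,3-dimethoxybenzene | COc1c(Br)ccc(Br)c1OC | starting material
2 | phenylboronic acid | OB(O)c1ccccc1 | starting material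
3 | 2,3-dimethoxy-1,4-diphenylbenzene | COc1c(-c2ccccc2)ccc(-c2ccccc2)c1OC | intermediate
4 | 1-bromo-3,4-dimethoxy-2,5-diphenylbenzene | COc1c(OC)c(-c2ccccc2)c(Br)cc1-c1ccccc1 | intermediate
5 | 1,1-dimethoxyethene | C=C(OC)OC | starting material
6 | 4,5-dimethoxy-3,6-diphenylbenzyne (1,2-didehydro-4,5-dimethoxy-3,6-diphenylbenzene) | COC1=C(c2ccccc2)C#CC(c2ccccc2)=C1OC | intermediate
7 | 3,4,7,7-tetramethoxy-2,5-diphenylbicyclo[4.2.0]octa-1,3,5-triene | COC1(OC)Cc2c1c(-c1ccccc1)c(OC)c(OC)c2-c1ccccc1 | intermediate
8 | 3,4-dimethoxy-2,5-diphenylbicyclo[4.2.0]octa-1,3,5-trien-7-one | O=C1Cc2c1c(-c1ccccc1)c(OC)c(OC)c2-c1ccccc1 | intermediate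
9 | 7-hydroxy-3,4-dimethoxy-2,5-diphenylbicyclo[4.2.0]octa-1,3,5-trien-7-yl 3-chloroperoxybenzoate (Criegee peroxyhemiketal) | OC1(OOC(=O)c2cccc(Cl)c2)Cc2c1c(-c1ccccc1)c(OC)c(OC)c2-c1ccccc1 | intermediate
10 | 5,6-dimethoxy-4,7-diphenylbenzofuran-2(3H)-one | O=C1Cc2c(O1)c(-c1ccccc1)c(OC)c(OC)c2-c1ccccc1 | intermediate
11 | 4-bromoanisole | COc1ccc(Br)cc1 | starting material
12 | 5,6-dimethoxy-3-(4-methoxyphenyl)-4,7-diphenylbenzofuran-2(3H)-one (racemic) | COc1ccc(cc1)C1C(=O)Oc2c1c(-c1ccccc1)c(OC)c(OC)c2-c1ccccc1 | intermediate
13 | 5,6-dihydroxy-3-(4-hydroxyphenyl)-4,7-diphenylbenzofuran-2(3H)-one (racemic) | Oc1ccc(cc1)C1C(=O)Oc2c1c(-c1ccccc1)c(O)c(O)c2-c1ccccc1 | intermediate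
14 | 5-hydroxy-3-(4-hydroxyphenyl)-4,7-diphenyl-1-benzofuran-2,6-dione | OC1=C(c2ccccc2)C2=C(c3ccc(O)cc3)C(=O)OC2=C(c2ccccc2)C1=O | intermediate
15 | 3-(4-hydroxyphenyl)-5-methoxy-4,7-diphenyl-1-benzofuran-2,6-dione | COC1=C(c2ccccc2)C2=C(c3ccc(O)cc3)C(=O)OC2=C(c2ccccc2)C1=O | target

**Step count and risks**
Total step count: 9. Longest linear sequence: 9 steps (1 to 15).

Steps most likely to fail:

1. Step 5. Migration of the methylene carbon in place of the aryl carbon, or peracid attack on the electron-rich ring, would divert material from the lactone. Fallback, from 4 and back to the route at 12: palladium-catalysed hydroxylation of 4 (Pd2(dba)3, tBuXPhos, KOH, 1,4-dioxane/H2O, 100 °C) would give 3,4-dimethoxy-2,5-diphenylphenol F1. Acid-mediated condensation of this phenol with 4-methoxymandelic acid (TsOH, 1,2-dichloroethane, reflux, water removal) would alkylate the only free ring position, which is ortho to the hydroxyl, and lactonise to give 12 directly. The route would then continue at step 7.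

2. Step 9. Methanolysis of the enol lactone, which is a vinylogous anhydride, may compete with etherification, or exchange at the hindered C5 may stall. Fallback, from 14 and back at 15: silylation with the bulky TBDPSCl (1.05 equiv, imidazole, CH2Cl2, 0 °C) should take the unhindered 4'-phenol and leave the hindered, hydrogen-bonded 5-OH, giving 3-[4-(tert-butyldiphenylsilyloxy)phenyl]-5-hydroxy-4,7-diphenyl-1-benzofuran-2,6-dione F2. O-Methylation of the one remaining hydroxyl with trimethylsilyldiazomethane (toluene/MeOH, 0 °C) would give 3-[4-(tert-butyldiphenylsilyloxy)phenyl]-5-methoxy-4,7-diphenyl-1-benzofuran-2,6-dione F3. Desilylation with HF·pyridine in THF would then give 15.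

3. Step 3. Amide may add to the aryne faster than the ketene acetal does, or deprotonation at the hindered ortho position may be slow. Fallback, from 4 and back at 7: a second bromination (Br2, AcOH, 40 °C) at the last free ring position would give 1,2-dibromo-4,5-dimethoxy-3,6-diphenylbenzene F4. Addition of n-BuLi (1.0 equiv) to this dibromide and 5 in toluene at −78 °C, then warming, would generate the same aryne 6 by bromine–lithium exchange and loss of LiBr with no amide nucleophile present. Capture of 6 by 5 gives 7.

**Further compounds**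
F1 | step 5 | 3,4-dimethoxy-2,5-diphenylphenol | COc1c(OC)c(-c2ccccc2)c(O)cc1-c1ccccc1
F2 | step 9 | 3-[4-(tert-butyldiphenylsilyloxy)phenyl]-5-hydroxy-4,7-diphenyl-1-benzofuran-2,6-dione | OC1=C(c2ccccc2)C2=C(c3ccc(O[Si](c4ccccc4)(c4ccccc4)C(C)(C)C)cc3)C(=O)OC2=C(c2ccccc2)C1=O
F3 | step 9 | 3-[4-(tert-butyldiphenylsilyloxy)phenyl]-5-methoxy-4,7-diphenyl-1-benzofuran-2,6-dione | COC1=C(c2ccccc2)C2=C(c3ccc(O[Si](c4ccccc4)(c4ccccc4)C(C)(C)C)cc3)C(=O)OC2=C(c2ccccc2)C1=O
F4 | step 3 | 1,2-dibromo-4,5-dimethoxy-3,6-diphenylbenzene | COc1c(OC)c(-c2ccccc2)c(Br)c(Br)c1-c1ccccc1
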